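## Retrosynthetic overview

1. The target is the cis,cis-(2S,3S,2''S,3''S)-3,3''-biflavanone. Unprimed locants (rings A, C, B) are used for the 5,7-dihydroxy half and double-primed locants (A'', C'', B'') for the 7-methoxy half. Each pyranone ring is cut at O1–C8a and C4–C4a into an aryne (ring A or A'') and a β-oxido acyl unit O–C2–C3–C4(=O).
2. Enabling feature: the units O–C2–C3–C4(=O) of ring C and O–C2''–C3''–C4''(=O) of ring C'' are joined C3–C3''. So C4(=O) is 1,4 to the oxygen on C2'', and C4''(=O) is 1,4 to the oxygen on C2. The core therefore folds into the cis-fused, exo,exo-diaryl bis-γ-lactone 9. Its four stereocentres are C2, C3, C3'', C2'' of the cis,cis target, and its lactone oxygen on C2'' is set free exactly when ring C closes.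
3. 9 comes from (2R,3R)-2,3-bis(4-methoxybenzyl)succinic acid 8. An auxiliary-controlled oxidative enolate homocoupling sets C3/C3'', and a double benzylic oxidative lactonization sets C2/C2''.
4. Ring order: rings B and B'' come with 1; two temporary γ-lactone rings form in step 4; one lactone is opened to an amide in step 5. Step 14 is a one-pot relay of two aryne annulations: ring A arrives and ring C closes on the remaining lactone, then the liberated C2'' alkoxide takes ring A'' and closes ring C'' last on the amide. Hydrogenolysis follows.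

Key step: step 14

Remark: the SMILES is read as the 2,3-cis/2'',3''-cis isomer (H-2/H-3 and H-2''/H-3'' on the same face of rings C and C''). Such 3-substituted cis-flavanones epimerise with base or acid, so the end-game is kept neutral.

## Route

Step 1
Reactants: 1 3-(4-methoxyphenyl)propanoic acid; 2 (S)-4-benzyl-1,3-oxazolidin-2-one
Product: 4 (S)-4-benzyl-3-[3-(4-methoxyphenyl)propanoyl]-1,3-oxazolidin-2-one, via mixed pivalic anhydride 3 (not isolated)
Conditions: PivCl, Et3N, THF, −20 °C; then LiCl, 2, −20 °C → rt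
Reagents that add atoms: none
Why: N-acylation of the oxazolidinone auxiliary through the mixed pivalic anhydride (LiCl/Et3N variant), which needs no strong base and forms no stereocentre.

Step 2
Reactants: 4 (S)-4-benzyl-3-[3-(4-methoxyphenyl)propanoyl]-1,3-oxazolidin-2-one (two molecules)
Product: 6 (2R,3R)-1,4-bis[(S)-4-benzyl-2-oxo-1,3-oxazolidin-3-yl]-2,3-bis(4-methoxybenzyl)butane-1,4-dione, via lithium enolate 5 (not isolated)
Conditions: LDA, THF, −78 °C; then TiCl4, −78 °C → rt
Reagents that add atoms: none
Why: oxidative homocoupling of an imide enolate (the enolate on tetravalent titanium passes one electron to the metal, which becomes trivalent titanium, and the α-carbonyl radicals dimerise), in which the benzyl group of each auxiliary shields one face of its chelated (Z)-enolate so that both new centres (C3 and C3'') should form with the same sense to give the (2R,3R) dimer, minor diastereomers being removed by crystallization.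

Step 3
Reactants: 6 (2R,3R)-1,4-bis[(S)-4-benzyl-2-oxo-1,3-oxazolidin-3-yl]-2,3-bis(4-methoxybenzyl)butane-1,4-dione
Product: 8 (2R,3R)-2,3-bis(4-methoxybenzyl)butanedioic acid, via dilithium diperoxoate 7 (not isolated)
Conditions: LiOH, H2O2, THF/H2O, 0 °C; Na2SO3; HCl (pH 2)
Reagents that add atoms: hydrogen peroxide, OO
Why: hydroperoxide cleavage of the N-acyl oxazolidinones (attack at the exocyclic carbonyl, sulfite reduction of the peracid), which runs without enolization so that C3 and C3'' should keep their configuration while auxiliary 2 is recovered.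

Step 4
Reactants: 8 (2R,3R)-2,3-bis(4-methoxybenzyl)butanedioic acid
Product: 9 (3S,3aS,6S,6aS)-3,6-bis(4-methoxyphenyl)tetrahydro-1H,4H-furo[3,4-c]furan-1,4-dione (cis-fused, both aryl groups exo)
Conditions: DDQ (2.5 equiv), AcOH, 80 °C
Reagents that add atoms: none
Why: double benzylic oxidative lactonization (hydride abstraction para to the methoxy group, 5-exo capture of each p-methoxybenzyl cation by the γ-carboxyl group), in which the (2R,3R) core can only give the cis-fused bicycle and each aryl group should take the exo face trans to the neighbouring acyl-bearing carbon, an outcome that reversible ionization of the p-methoxybenzylic C–O bonds in hot acetic acid also favours, which fixes C2 and C2''.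

Step 5
Reactants: 9 (3S,3aS,6S,6aS)-3,6-bis(4-methoxyphenyl)tetrahydro-1H,4H-furo[3,4-c]furan-1,4-dione
Product: 10 (3S,4S,5S)-3-[(S)-hydroxy(4-methoxyphenyl)methyl]-5-(4-methoxyphenyl)-4-(morpholine-4-carbonyl)oxolan-2-one
Conditions: morpholine, AlMe3 (1.0 equiv each), CH2Cl2, 0 °C; then 9, −20 → 0 °C; aq. potassium sodium tartrate
Reagents that add atoms: morpholine, C1COCCN1
Why: aluminium amide aminolysis of a lactone, expected to stop after one opening because the strained cis-fused bis-lactone is more electrophilic than the monocyclic γ-lactone it leaves behind (unreacted 9 is recycled), and since 9 is C2-symmetric either lactone gives the same product with no stereocentre touched.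

Step 6
Reactants: 10 (3S,4S,5S)-3-[(S)-hydroxy(4-methoxyphenyl)methyl]-5-(4-methoxyphenyl)-4-(morpholine-4-carbonyl)oxolan-2-one
Product: 11 (3S,4S,5S)-5-(4-methoxyphenyl)-3-[(S)-(4-methoxyphenyl)(trimethylsilyloxy)methyl]-4-(morpholine-4-carbonyl)oxolan-2-one
Conditions: TMSCl, imidazole, CH2Cl2, 0 °C (used without chromatography)
Reagents that add atoms: chlorotrimethylsilane, C[Si](C)(C)Cl
Why: O-silylation of the secondary alcohol, which blocks relactonization and stores the C2 oxygen as a latent alkoxide for step 14 without touching a stereocentre.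

Step 7
Reactants: 12 3,5-bis(benzyloxy)phenol
Product: 13 3,5-bis(benzyloxy)phenyl N-(propan-2-yl)carbamate
Conditions: i-PrNCO, Et3N (cat.), CH2Cl2, rt
Reagents that add atoms: isopropyl isocyanate, CC(C)N=C=O
Why: addition of the phenol to an isocyanate (carbamoylation) installs a strong ortho-directing group that can later be removed under mild base.

Step 8
Reactants: 13 3,5-bis(benzyloxy)phenyl N-(propan-2-yl)carbamate
Product: 17 3,5-bis(benzyloxy)-2-(trimethylsilyl)phenyl N-(propan-2-yl)carbamate, via N-silyl carbamate 14 (not isolated), via aryllithium 15 (not isolated), via disilyl carbamate 16 (not isolated)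
Conditions: TBSOTf, TMEDA, Et2O, 0 °C → rt; n-BuLi, TMEDA, −78 °C; TMSCl, −78 °C → rt; aq. NaHSO4
Reagents that add atoms: chlorotrimethylsilane, C[Si](C)(C)Cl
Why: directed ortho-metalation of an O-aryl carbamate (N–H masked in the flask as N-silyl) at the position flanked by the carbamate and a benzyloxy group (the two such positions are equivalent), followed by C-silylation and loss of the N-silyl group on work-up.

Step 9
Reactants: 17 3,5-bis(benzyloxy)-2-(trimethylsilyl)phenyl N-(propan-2-yl)carbamate
Product: 19 3,5-bis(benzyloxy)-2-(trimethylsilyl)phenyl trifluoromethanesulfonate, via silylphenol 18 (not isolated)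
Conditions: DBU, Et2NH, MeCN, 40 °C; then PhNTf2, rt
Reagents that add atoms: N-phenylbis(trifluoromethanesulfonimide), O=S(=O)(N(c1ccccc1)S(=O)(=O)C(F)(F)F)C(F)(F)F
Why: E1cB cleavage of the N-monoalkyl carbamate (the isocyanate is trapped by diethylamine) and triflation of the phenoxide in the same flask, the usual end of the carbamate route to ortho-silylaryl triflates.

Step 10
Reactants: 20 2-(benzyloxy)-4-methoxybenzaldehyde
Product: 22 2-(benzyloxy)-4-methoxyphenol, via aryl formate 21 (not isolated)
Conditions: mCPBA, CH2Cl2, 0 °C → rt; then K2CO3, MeOH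
Reagents that add atoms: 3-chloroperbenzoic acid, O=C(OO)c1cccc(Cl)c1
Why: Baeyer–Villiger (Dakin-type) oxidation of an electron-rich benzaldehyde with aryl migration, then methanolysis of the formate, which places the phenol where only one ortho position is free and so fixes the regiochemistry of step 12.

Step 11
Reactants: 22 2-(benzyloxy)-4-methoxyphenol
Product: 23 2-(benzyloxy)-4-methoxyphenyl N-(propan-2-yl)carbamate
Conditions: i-PrNCO, Et3N (cat.), CH2Cl2, rt
Reagents that add atoms: isopropyl isocyanate, CC(C)N=C=O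
Why: carbamoylation of the phenol with an isocyanate, as in step 7.

Step 12
Reactants: 23 2-(benzyloxy)-4-methoxyphenyl N-(propan-2-yl)carbamate
Product: 27 2-(benzyloxy)-4-methoxy-6-(trimethylsilyl)phenyl N-(propan-2-yl)carbamate, via N-silyl carbamate 24 (not isolated), via aryllithium 25 (not isolated), via disilyl carbamate 26 (not isolated)
Conditions: TBSOTf, TMEDA, Et2O, 0 °C → rt; n-BuLi, TMEDA, −78 °C; TMSCl, −78 °C → rt; aq. NaHSO4
Reagents that add atoms: chlorotrimethylsilane, C[Si](C)(C)Cl
Why: directed ortho-metalation and silylation as in step 8, expected at C6 because it is the only free position ortho to the carbamate, which is a stronger director than the two ether oxygens that flank C3.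

Step 13
Reactants: 27 2-(benzyloxy)-4-methoxy-6-(trimethylsilyl)phenyl N-(propan-2-yl)carbamate
Product: 29 2-(benzyloxy)-4-methoxy-6-(trimethylsilyl)phenyl trifluoromethanesulfonate, via silylphenol 28 (not isolated)
Conditions: DBU, Et2NH, MeCN, 40 °C; then PhNTf2, rt
Reagents that add atoms: N-phenylbis(trifluoromethanesulfonimide), O=S(=O)(N(c1ccccc1)S(=O)(=O)C(F)(F)F)C(F)(F)F
Why: carbamate cleavage and triflation in one flask as in step 9, giving the precursor of the aryne that carries the 5''-benzyloxy and 7''-methoxy groups.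

Step 14
Reactants: 11 (3S,4S,5S)-5-(4-methoxyphenyl)-3-[(S)-(4-methoxyphenyl)(trimethylsilyloxy)methyl]-4-(morpholine-4-carbonyl)oxolan-2-one; 19 3,5-bis(benzyloxy)-2-(trimethylsilyl)phenyl trifluoromethanesulfonate; 29 2-(benzyloxy)-4-methoxy-6-(trimethylsilyl)phenyl trifluoromethanesulfonate
Product: 34 (2S,3S)-5,7-bis(benzyloxy)-3-[(2S,3S)-5-(benzyloxy)-7-methoxy-2-(4-methoxyphenyl)-4-oxochroman-3-yl]-2-(4-methoxyphenyl)chroman-4-one, via aryne 30 (not isolated), via potassium alkoxide 31 (not isolated), via aryne 32 (not isolated), via tetrahedral adduct 33 (not isolated)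
Conditions: 11, 19 (1.0 equiv), KF, 18-crown-6, THF, 0 °C → rt; then 29 (1.5 equiv), KF, 18-crown-6, rt; AcOH, 0 °C
Reagents that add atoms: none
Why: Proposed new method: fluoride unmasks the C2 alkoxide of 11 and the aryne 30 side by side; the alkoxide adds to the aryne carbon remote from the 3-benzyloxy group and the resulting aryl anion attacks the lactone carbonyl C4 (6-exo-trig acyl substitution), which closes ring C and expels the lactone oxygen as the C2'' alkoxide 31. Only then does a nucleophile exist for the second aryne 32: the same O-arylation and 6-exo-trig attack of the aryl anion, now on the amide carbonyl C4'', closes ring C'' last and stores it as the tetrahedral adduct 33 until the acetic acid quench releases ketone 34. The closest known reaction types are the annulation of arynes with salicylates to xanthones, the insertion of arynes into the O–C(acyl) bond of carboxylic acids and the acyl-alkylation of arynes by β-keto esters; the aliphatic β-oxido lactone and amide partners and the relay through the lactone leaving group are new. No bond to C2, C3, C3'' or C2'' is formed or broken, so no stereocentre is created and the cis,cis (2S,3S,2''S,3''S) array is simply that of the exo,exo bis-lactone 9. The step needs aryne regioselectivity (secured by the 3-benzyloxy group, which stabilises the ortho aryl anion and so puts oxygen on C8a/C8a'' and the acyl carbon on C4a/C4a'' next to the 5-oxygen), acylation rather than protonation of the aryl anion (aprotic medium, silyl ether as alkoxide source, six-membered transition state), attack of the second aryl anion on the amide C4'' through a six-membered ring rather than on the deactivated 2,4,6-trioxygenated ketone C4 through a seven-membered ring, and no crossover of the arynes (19 is the limiting reagent and is consumed before 29 is added). Retro-aldol cleavage and epimerisation at C3 or C3'' should be held back by the low temperature, by the hemiketal resting state of 31 and by the fact that the ring C'' ketone is only set free in the buffered quench.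

Step 15
Reactants: 34 (2S,3S)-5,7-bis(benzyloxy)-3-[(2S,3S)-5-(benzyloxy)-7-methoxy-2-(4-methoxyphenyl)-4-oxochroman-3-yl]-2-(4-methoxyphenyl)chroman-4-one
Product: 35 (2S,3S)-5,7-dihydroxy-3-[(2S,3S)-5-hydroxy-7-methoxy-2-(4-methoxyphenyl)-4-oxochroman-3-yl]-2-(4-methoxyphenyl)chroman-4-one (CNP0184936.4)
Conditions: H2 (1 atm), Pd/C (10 %), EtOAc, rt
Reagents that add atoms: none
Why: hydrogenolysis of the three primary benzyl aryl ethers under neutral conditions, which should be faster than cleavage of the cyclic secondary C2–O1 and C2''–O1'' bonds and leaves the four epimerisable stereocentres untouched.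

## Compound list

1 | 3-(4-methoxyphenyl)propanoic acid | COc1ccc(CCC(=O)O)cc1 | starting material
2 | (S)-4-benzyl-1,3-oxazolidin-2-one | O=C1N[C@@H](Cc2ccccc2)CO1 | starting material
3 | mixed anhydride of 1 with pivalic acid | COc1ccc(CCC(=O)OC(=O)C(C)(C)C)cc1 | intermediate
4 | (S)-4-benzyl-3-[3-(4-methoxyphenyl)propanoyl]-1,3-oxazolidin-2-one | COc1ccc(CCC(=O)N2C(=O)OC[C@@H]2Cc2ccccc2)cc1 | intermediate
5 | lithium (Z)-enolate of 4 | COc1ccc(C/C=C(\[O-])N2C(=O)OC[C@@H]2Cc2ccccc2)cc1.[Li+] | intermediate
6 | (2R,3R)-1,4-bis[(S)-4-benzyl-2-oxo-1,3-oxazolidin-3-yl]-2,3-bis(4-methoxybenzyl)butane-1,4-dione | COc1ccc(C[C@@H](C(=O)N2C(=O)OC[C@@H]2Cc2ccccc2)[C@@H](Cc2ccc(OC)cc2)C(=O)N2C(=O)OC[C@@H]2Cc2ccccc2)cc1 | intermediate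
7 | dilithium (2R,3R)-2,3-bis(4-methoxybenzyl)butanediperoxoate | COc1ccc(C[C@@H](C(=O)O[O-])[C@@H](Cc2ccc(OC)cc2)C(=O)O[O-])cc1.[Li+].[Li+] | intermediate
8 | (2R,3R)-2,3-bis(4-methoxybenzyl)butanedioic acid | COc1ccc(C[C@@H](C(=O)O)[C@@H](Cc2ccc(OC)cc2)C(=O)O)cc1 | intermediate
9 | (3S,3aS,6S,6aS)-3,6-bis(4-methoxyphenyl)tetrahydro-1H,4H-furo[3,4-c]furan-1,4-dione | COc1ccc([C@H]2OC(=O)[C@H]3[C@@H]2C(=O)O[C@@H]3c2ccc(OC)cc2)cc1 | intermediate
10 | (3S,4S,5S)-3-[(S)-hydroxy(4-methoxyphenyl)methyl]-5-(4-methoxyphenyl)-4-(morpholine-4-carbonyl)oxolan-2-one | COc1ccc([C@@H](O)[C@H]2C(=O)O[C@H](c3ccc(OC)cc3)[C@H]2C(=O)N2CCOCC2)cc1 | intermediate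
11 | O-trimethylsilyl ether of 10 | COc1ccc([C@@H](O[Si](C)(C)C)[C@H]2C(=O)O[C@H](c3ccc(OC)cc3)[C@H]2C(=O)N2CCOCC2)cc1 | intermediate
12 | 3,5-bis(benzyloxy)phenol | Oc1cc(OCc2ccccc2)cc(OCc2ccccc2)c1 | starting material
13 | 3,5-bis(benzyloxy)phenyl N-(propan-2-yl)carbamate | CC(C)NC(=O)Oc1cc(OCc2ccccc2)cc(OCc2ccccc2)c1 | intermediate
14 | N-(tert-butyldimethylsilyl) derivative of 13 | CC(C)N(C(=O)Oc1cc(OCc2ccccc2)cc(OCc2ccccc2)c1)[Si](C)(C)C(C)(C)C | intermediate
15 | 2-lithio derivative of 14 | CC(C)N(C(=O)Oc1cc(OCc2ccccc2)cc(OCc2ccccc2)c1[Li])[Si](C)(C)C(C)(C)C | intermediate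
16 | 2-(trimethylsilyl) derivative of 14 | CC(C)N(C(=O)Oc1cc(OCc2ccccc2)cc(OCc2ccccc2)c1[Si](C)(C)C)[Si](C)(C)C(C)(C)C | intermediate
17 | 3,5-bis(benzyloxy)-2-(trimethylsilyl)phenyl N-(propan-2-yl)carbamate | CC(C)NC(=O)Oc1cc(OCc2ccccc2)cc(OCc2ccccc2)c1[Si](C)(C)C | intermediate
18 | 3,5-bis(benzyloxy)-2-(trimethylsilyl)phenol (present as its DBU salt) | Oc1cc(OCc2ccccc2)cc(OCc2ccccc2)c1[Si](C)(C)C | intermediate
19 | 3,5-bis(benzyloxy)-2-(trimethylsilyl)phenyl trifluoromethanesulfonate | C[Si](C)(C)c1c(OCc2ccccc2)cc(OCc2ccccc2)cc1OS(=O)(=O)C(F)(F)F | intermediate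
20 | 2-(benzyloxy)-4-methoxybenzaldehyde | COc1ccc(C=O)c(OCc2ccccc2)c1 | starting material
21 | 2-(benzyloxy)-4-methoxyphenyl formate | COc1ccc(OC=O)c(OCc2ccccc2)c1 | intermediate
22 | 2-(benzyloxy)-4-methoxyphenol | COc1ccc(O)c(OCc2ccccc2)c1 | intermediate
23 | 2-(benzyloxy)-4-methoxyphenyl N-(propan-2-yl)carbamate | COc1ccc(OC(=O)NC(C)C)c(OCc2ccccc2)c1 | intermediate
24 | N-(tert-butyldimethylsilyl) derivative of 23 | COc1ccc(OC(=O)N(C(C)C)[Si](C)(C)C(C)(C)C)c(OCc2ccccc2)c1 | intermediate
25 | 6-lithio derivative of 24 | COc1cc([Li])c(OC(=O)N(C(C)C)[Si](C)(C)C(C)(C)C)c(OCc2ccccc2)c1 | intermediate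
26 | 6-(trimethylsilyl) derivative of 24 | COc1cc([Si](C)(C)C)c(OC(=O)N(C(C)C)[Si](C)(C)C(C)(C)C)c(OCc2ccccc2)c1 | intermediate
27 | 2-(benzyloxy)-4-methoxy-6-(trimethylsilyl)phenyl N-(propan-2-yl)carbamate | COc1cc([Si](C)(C)C)c(OC(=O)NC(C)C)c(OCc2ccccc2)c1 | intermediate
28 | 2-(benzyloxy)-4-methoxy-6-(trimethylsilyl)phenol (present as its DBU salt) | COc1cc([Si](C)(C)C)c(O)c(OCc2ccccc2)c1 | intermediate
29 | 2-(benzyloxy)-4-methoxy-6-(trimethylsilyl)phenyl trifluoromethanesulfonate | COc1cc([Si](C)(C)C)c(OS(=O)(=O)C(F)(F)F)c(OCc2ccccc2)c1 | intermediate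
30 | 3,5-bis(benzyloxy)benzyne | C1#CC(OCc2ccccc2)=CC(OCc2ccccc2)=C1 | intermediate
31 | potassium alkoxide of (2S,3S)-5,7-bis(benzyloxy)-3-[(2S,3S)-3-hydroxy-3-(4-methoxyphenyl)-1-(morpholin-4-yl)-1-oxopropan-2-yl]-2-(4-methoxyphenyl)chroman-4-one (ring C closed; in equilibrium with its cyclic hemiketal alkoxide) | COc1ccc([C@H]2Oc3cc(OCc4ccccc4)cc(OCc4ccccc4)c3C(=O)[C@H]2[C@H](C(=O)N2CCOCC2)[C@H]([O-])c2ccc(OC)cc2)cc1.[K+] | intermediate
32 | 3-(benzyloxy)-5-methoxybenzyne | COC1=CC#CC(OCc2ccccc2)=C1 | intermediate
33 | potassium salt of the C4'' morpholine hemiaminal of 34 (tetrahedral adduct of the ring C'' closure) | COc1ccc([C@H]2Oc3cc(OCc4ccccc4)cc(OCc4ccccc4)c3C(=O)[C@H]2[C@@H]2C([O-])(N5CCOCC5)c3c(OCc4ccccc4)cc(OC)cc3O[C@@H]2c2ccc(OC)cc2)cc1.[K+] | intermediate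
34 | (2S,3S)-5,7-bis(benzyloxy)-3-[(2S,3S)-5-(benzyloxy)-7-methoxy-2-(4-methoxyphenyl)-4-oxochroman-3-yl]-2-(4-methoxyphenyl)chroman-4-one | COc1ccc([C@H]2Oc3cc(OCc4ccccc4)cc(OCc4ccccc4)c3C(=O)[C@H]2[C@@H]2C(=O)c3c(OCc4ccccc4)cc(OC)cc3O[C@@H]2c2ccc(OC)cc2)cc1 | intermediate
35 | (2S,3S)-5,7-dihydroxy-3-[(2S,3S)-5-hydroxy-7-methoxy-2-(4-methoxyphenyl)-4-oxochroman-3-yl]-2-(4-methoxyphenyl)chroman-4-one | COc1ccc([C@H]2Oc3cc(O)cc(O)c3C(=O)[C@H]2[C@@H]2C(=O)c3c(O)cc(OC)cc3O[C@@H]2c2ccc(OC)cc2)cc1 | target

## Step count and risks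

Total step count: 15. Longest linear sequence: 8 steps (steps 1–6, 14, 15); the two aryne precursors take 3 steps (7–9) and 4 steps (10–13).

The three steps most likely to fail:

Step 14 (proposed new method). The aryl anions may be protonated before they acylate, which would give simple aryl ethers. The potassium alkoxides may undergo retro-aldol cleavage or C3 epimerisation while they wait for an aryne. The two arynes may cross over, or the second aryl anion may add to the ring C ketone. The fallback uses known chemistry: aryllithium addition to lactones, then intramolecular nucleophilic aromatic substitution ortho to a ketone. It sets out from 9 and comes back at 34. 2,4-Bis(benzyloxy)-6-fluorophenyllithium (one equivalent) and then 2-(benzyloxy)-6-chloro-4-methoxyphenyllithium would be added to the two lactone carbonyls of 9; both are made from the aryl bromides by bromine–lithium exchange in THF at −78 °C. Aqueous work-up should give (2S,3S)-1-[2,4-bis(benzyloxy)-6-fluorophenyl]-4-[2-(benzyloxy)-6-chloro-4-methoxyphenyl]-2,3-bis[(S)-hydroxy(4-methoxyphenyl)methyl]butane-1,4-dione F1, in equilibrium with its bis-hemiketal. Cs2CO3 in DMF at 0 °C should then let the C2 hydroxyl displace the fluoride ortho to its ketone and close ring C, giving (2S,3S)-5,7-bis(benzyloxy)-3-[(2S,3S)-1-[2-(benzyloxy)-6-chloro-4-methoxyphenyl]-3-hydroxy-3-(4-methoxyphenyl)-1-oxopropan-2-yl]-2-(4-methoxyphenyl)chroman-4-one F2. Warming to about 40 °C should displace the less reactive chloride and close ring C'' last, giving 34 with no bond at a stereocentre broken.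

Step 4. The p-methoxybenzylic cation may lose the C3 proton (styrene formation and loss of the C3 or C3'' stereocentre) or be over-oxidised before the carboxyl group captures it. The fallback sets out from 8 and comes back at 9 by radical bromination and silver-assisted substitution. NBS (2.1 equiv) with catalytic dibenzoyl peroxide in PhCF3 at 80 °C should give (2R,3R)-2,3-bis[bromo(4-methoxyphenyl)methyl]butanedioic acid F3, as epimers at the two C–Br carbons. Ag2CO3 in MeCN at 0 °C should ionise each bromide next to a carboxylate, a far better trap than the neutral acid, and converge on 9.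

Step 15. Hydrogenolytic cleavage of the benzylic C2–O1 and C2''–O1'' bonds of rings C and C'' (both are p-methoxybenzylic aryl ethers) may compete with the slow cleavage of the hindered 5- and 5''-benzyl ethers. The fallback sets out from 34 and comes back at 35 by Lewis acid dealkylation instead of hydrogenolysis: BCl3 with pentamethylbenzene as cation scavenger, CH2Cl2, −78 °C, then MeOH. This fallback makes no new compound (F0).

Further compounds
F1 | step 14 | (2S,3S)-1-[2,4-bis(benzyloxy)-6-fluorophenyl]-4-[2-(benzyloxy)-6-chloro-4-methoxyphenyl]-2,3-bis[(S)-hydroxy(4-methoxyphenyl)methyl]butane-1,4-dione | COc1ccc([C@@H](O)[C@@H](C(=O)c2c(F)cc(OCc3ccccc3)cc2OCc2ccccc2)[C@H](C(=O)c2c(Cl)cc(OC)cc2OCc2ccccc2)[C@H](O)c2ccc(OC)cc2)cc1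
F2 | step 14 | (2S,3S)-5,7-bis(benzyloxy)-3-[(2S,3S)-1-[2-(benzyloxy)-6-chloro-4-methoxyphenyl]-3-hydroxy-3-(4-methoxyphenyl)-1-oxopropan-2-yl]-2-(4-methoxyphenyl)chroman-4-one | COc1ccc([C@H]2Oc3cc(OCc4ccccc4)cc(OCc4ccccc4)c3C(=O)[C@H]2[C@H](C(=O)c2c(Cl)cc(OC)cc2OCc2ccccc2)[C@H](O)c2ccc(OC)cc2)cc1
F3 | step 4 | (2R,3R)-2,3-bis[bromo(4-methoxyphenyl)methyl]butanedioic acid | COc1ccc(C(Br)[C@@H](C(=O)O)[C@@H](C(Br)c2ccc(OC)cc2)C(=O)O)cc1
F0 | step 15 | none | none
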